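**Plan**

- Labels (elemane numbering): ring A = cyclohexane C5–C6–C7–C8–C9–C10; ring B = lactone O–C6–C7–C11(=C13H2)–C12(=O). C8 carries the angelate, C10 the methyl and vinyl groups, C5 the acrylic acid (C4, C3, C15).
- Cuts, in order: the C15 acid back to an isopropenyl methyl and the C8 ester back to the alcohol; then C11–C12 and C6–C7 together, which opens rings A and B to an acyclic allenyl aldehyde plus CO2; then C7–C8 (propargylboration of a C8 aldehyde); then C5–C10 (Ireland–Claisen) to an allylic ester of 3-methylbut-3-enoic acid.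
- Enabling feature: C11 bears the exocyclic methylene C13 and lies between the carbonyl C12 and the ring-fusion carbon C7, which is bonded to the carbinol C6. This is the retron of a 2-carboxyallyl metal (allene C7=C11=C13 plus CO2) adding through C7 to a C6 aldehyde, so rings A and B form in one event from three components.
- Forward: the chain is joined first (C5–C10, then C7–C8), rings A and B arise together in the key step, then the angelate and the C15 acid are installed.
- Stereochemistry: C5 and C10 from a chiral boron enolate Claisen rearrangement; C8 from reagent-controlled propargylboration; C6 and C7 from the chair–chair transition state of the key step, steered by C5, C8 and the quaternary C10; the Z-enoate from angelic acid.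

Key step: step 10

Remark (assumption): the sense of induction of the two diazaborolidine controllers (steps 3 and 7) is assigned from their chair transition-state models, not from memory of a specific result; both antipodes of 1,2-diphenylethane-1,2-diamine are commercial, so the mirror-image controller would be used if either sense proves opposite.

**Route**

Step 1
Reactants: 1 tert-butyl(but-3-yn-1-yloxy)dimethylsilane
Product: 3 (2E)-5-{[tert-butyl(dimethyl)silyl]oxy}-3-methylpent-2-en-1-ol, via alkenylalane 2 (not isolated)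
Conditions: Me3Al (2 equiv), Cp2ZrCl2 (0.2 equiv), CH2Cl2, 0 °C to rt; then n-BuLi, (CH2O)n, THF, −78 °C to rt
Reagents that add atoms: trimethylaluminium, C[Al](C)C; paraformaldehyde (formaldehyde unit), C=O
Why: Negishi zirconium-catalysed carboalumination adds methyl and aluminium syn across the terminal alkyne (methyl to the internal carbon), and the alkenylalanate formed with n-BuLi is hydroxymethylated with retention, so the trisubstituted alkene should form with E geometry.

Step 2
Reactants: 3 (2E)-5-{[tert-butyl(dimethyl)silyl]oxy}-3-methylpent-2-en-1-ol; 4 3-methylbut-3-enoic acid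
Product: 5 (2E)-5-{[tert-butyl(dimethyl)silyl]oxy}-3-methylpent-2-en-1-yl 3-methylbut-3-enoate
Conditions: DCC, DMAP (5 mol%), CH2Cl2, 0 °C
Reagents that add atoms: none
Why: Steglich esterification of a primary allylic alcohol, run cold with little DMAP so that the β,γ-unsaturated acyl group does not move into conjugation.

Step 3
Reactants: 5 (2E)-5-{[tert-butyl(dimethyl)silyl]oxy}-3-methylpent-2-en-1-yl 3-methylbut-3-enoate
Product: 7 (2S,3S)-5-{[tert-butyl(dimethyl)silyl]oxy}-3-ethenyl-3-methyl-2-(prop-1-en-2-yl)pentanoic acid, via boron enolate 6 (not isolated)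
Conditions: (4R,5R)-2-bromo-1,3-bis{[3,5-bis(trifluoromethyl)phenyl]sulfonyl}-4,5-diphenyl-1,3,2-diazaborolidine (1.2 equiv), Et3N, toluene/hexane, −78 °C, then 4 °C; aq. work-up
Reagents that add atoms: none
Why: Enantioselective Ireland–Claisen rearrangement through a chiral boron enolate, in which amine-mediated enolization in the non-polar medium should give the enolate with the isopropenyl group cis to the allylic oxygen, the chair [3,3] shift with the (E)-alkene then joins C5 to C10 in the like (2S,3S) sense (isopropenyl and methyl axial in the chair), and the sulfonamide ligands on boron select the enolate face.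

Step 4
Reactants: 7 (2S,3S)-5-{[tert-butyl(dimethyl)silyl]oxy}-3-ethenyl-3-methyl-2-(prop-1-en-2-yl)pentanoic acid
Product: 8 (2S,3S)-5-{[tert-butyl(dimethyl)silyl]oxy}-3-ethenyl-N-methoxy-N,3-dimethyl-2-(prop-1-en-2-yl)pentanamide
Conditions: CDI, CH2Cl2, rt; then MeNH(OMe)·HCl, rt
Reagents that add atoms: N,O-dimethylhydroxylamine hydrochloride, CNOC.Cl
Why: Weinreb amide formation through the acyl imidazole needs no added base, which protects the α-stereocentre C5, and the amide later serves as a masked aldehyde.

Step 5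
Reactants: 8 (2S,3S)-5-{[tert-butyl(dimethyl)silyl]oxy}-3-ethenyl-N-methoxy-N,3-dimethyl-2-(prop-1-en-2-yl)pentanamide
Product: 9 (2S,3S)-3-ethenyl-5-hydroxy-N-methoxy-N,3-dimethyl-2-(prop-1-en-2-yl)pentanamide
Conditions: HF·pyridine, pyridine, THF, 0 °C to rt; crude used at once
Reagents that add atoms: none
Why: Buffered fluoride cleavage of the primary silyl ether leaves the amide and the alkenes untouched, and immediate use of the crude alcohol avoids slow lactonization onto the amide.

Step 6
Reactants: 9 (2S,3S)-3-ethenyl-5-hydroxy-N-methoxy-N,3-dimethyl-2-(prop-1-en-2-yl)pentanamide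
Product: 10 (2S,3S)-3-ethenyl-N-methoxy-N,3-dimethyl-5-oxo-2-(prop-1-en-2-yl)pentanamide
Conditions: Dess–Martin periodinane, CH2Cl2, 0 °C to rt
Reagents that add atoms: none
Why: Dess–Martin oxidation of the primary alcohol gives an aldehyde whose α-carbon (C9) is a methylene next to the quaternary C10, so no stereocentre can epimerize.

Step 7
Reactants: 10 (2S,3S)-3-ethenyl-N-methoxy-N,3-dimethyl-5-oxo-2-(prop-1-en-2-yl)pentanamide; 11 tributyl(propa-1,2-dien-1-yl)stannane
Product: 12 (2S,3S,5R)-3-ethenyl-5-hydroxy-N-methoxy-N,3-dimethyl-2-(prop-1-en-2-yl)octa-6,7-dienamide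
Conditions: 11, (4S,5S)-2-bromo-1,3-bis[(4-methylphenyl)sulfonyl]-4,5-diphenyl-1,3,2-diazaborolidine, CH2Cl2, 0 °C to rt; then 10, −78 °C; aq. work-up
Reagents that add atoms: none
Why: Reagent-controlled asymmetric propargylboration, in which the allenylstannane is transmetalated with allylic transposition to a B-propargyl diazaborolidine that adds to the aldehyde through a cyclic SE2' chair to give the buta-2,3-dienyl carbinol, with C8 set as R by the chiral ligand because the remote C10 centre has little 1,3-influence.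

Step 8
Reactants: 12 (2S,3S,5R)-3-ethenyl-5-hydroxy-N-methoxy-N,3-dimethyl-2-(prop-1-en-2-yl)octa-6,7-dienamide
Product: 13 (2S,3S,5R)-5-{[tert-butyl(dimethyl)silyl]oxy}-3-ethenyl-N-methoxy-N,3-dimethyl-2-(prop-1-en-2-yl)octa-6,7-dienamide
Conditions: TBSOTf, 2,6-lutidine, CH2Cl2, −78 °C to 0 °C
Reagents that add atoms: tert-butyldimethylsilyl trifluoromethanesulfonate, CC(C)(C)[Si](C)(C)OS(=O)(=O)C(F)(F)F
Why: Standard silylation of the secondary allenyl carbinol with a silyl triflate and a hindered base, which keeps O8 out of lactol formation in step 9 and out of lactonization in step 10.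

Step 9
Reactants: 13 (2S,3S,5R)-5-{[tert-butyl(dimethyl)silyl]oxy}-3-ethenyl-N-methoxy-N,3-dimethyl-2-(prop-1-en-2-yl)octa-6,7-dienamide
Product: 14 (2S,3S,5R)-5-{[tert-butyl(dimethyl)silyl]oxy}-3-ethenyl-3-methyl-2-(prop-1-en-2-yl)octa-6,7-dienal
Conditions: i-Bu2AlH, THF, −78 °C; aq. potassium sodium tartrate
Reagents that add atoms: none
Why: Weinreb amide reduction stops at the chelated tetrahedral aluminate, which gives the aldehyde only on work-up, so over-reduction and epimerization at C5 should be avoided.

Step 10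
Reactants: 14 (2S,3S,5R)-5-{[tert-butyl(dimethyl)silyl]oxy}-3-ethenyl-3-methyl-2-(prop-1-en-2-yl)octa-6,7-dienal
Product: 17 (3aS,4R,6S,7S,7aR)-4-{[tert-butyl(dimethyl)silyl]oxy}-6-ethenyl-6-methyl-3-methylidene-7-(prop-1-en-2-yl)hexahydro-1-benzofuran-2(3H)-one, via nickelalactone 15 (not isolated), via hydroxy acid 16 (not isolated)
Conditions: Ni(cod)2 (1.2 equiv), DBU (2.5 equiv), CO2 (1 atm), THF, 0 °C, slow addition of 14, then rt; 1 M HCl; then TsOH (cat.), CH2Cl2, rt
Reagents that add atoms: carbon dioxide, O=C=O
Why: Proposed new method: zerovalent nickel should couple CO2 with the terminal C11=C13 bond of the allene (new C–C bond at the central carbon C11) to give the allylnickel carboxylate 15, whose γ-carbon C7 adds to the tethered C6 aldehyde through a six-membered chair transition state, and acidification releases hydroxy acid 16, which lactonizes. The closest known reaction types are the stoichiometric nickel-mediated sequential addition of CO2 and an aryl aldehyde to a terminal allene and the intramolecular addition of 2-carboalkoxyallylnickel species to aldehydes; new here is the ring-forming use with a tethered aliphatic aldehyde present from the start, which is why 14 is added slowly to a CO2-saturated nickel/DBU solution so that carboxylation outruns direct nickel-mediated aldehyde–allene coupling. Ring A closes in a 6-exo-trig allylation (SE2') and lactone ring B in a 5-exo-trig acyl substitution of O6 on C12. C6 and C7 are set together in a chair–chair (trans-decalin-like) array in which the allyl unit has C8 anti to C13 and the C6–O and C7–C11 bonds are both equatorial, which gives the trans-fused lactone; the usual cis outcome of such cyclizations, reached from the other allyl geometry, needs an axial C6–O bond that is 1,3-syn to an axial carbon substituent of the quaternary C10 in either chair, and syn/anti equilibration of the allylnickel should let the unhindered trans pathway win. The facial sense follows from the chair that keeps the C5 isopropenyl and C10 vinyl groups equatorial; its cost, a 1,3-diaxial C10 methyl/C8 oxygen contact, is the one present in the target itself, and it places the C8–O bond gauche and not antiperiplanar to the forming bond, which leaves the allyl unit most nucleophilic. Also needed are CO2 uptake at C11 only (terminal monosubstituted allene, with the vinyl and isopropenyl groups inert), lactonization at O6 only (O8 stays silylated) and retention at C5 (hindered α-hydrogen, CO2-buffered base, 0 °C).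

Step 11
Reactants: 17 (3aS,4R,6S,7S,7aR)-4-{[tert-butyl(dimethyl)silyl]oxy}-6-ethenyl-6-methyl-3-methylidene-7-(prop-1-en-2-yl)hexahydro-1-benzofuran-2(3H)-one
Product: 18 (3aR,4R,6S,7S,7aR)-6-ethenyl-4-hydroxy-6-methyl-3-methylidene-7-(prop-1-en-2-yl)hexahydro-1-benzofuran-2(3H)-one
Conditions: HF·pyridine, THF, 0 °C to rt
Reagents that add atoms: none
Why: Acidic fluoride desilylation frees the axial C8 hydroxyl without conjugate addition to the methylene lactone and without base that could move the lactone to O8.

Step 12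
Reactants: 18 (3aR,4R,6S,7S,7aR)-6-ethenyl-4-hydroxy-6-methyl-3-methylidene-7-(prop-1-en-2-yl)hexahydro-1-benzofuran-2(3H)-one; 19 angelic acid [(2Z)-2-methylbut-2-enoic acid]
Product: 20 (3aR,4R,6S,7S,7aR)-6-ethenyl-6-methyl-3-methylidene-2-oxo-7-(prop-1-en-2-yl)octahydro-1-benzofuran-4-yl (2Z)-2-methylbut-2-enoate
Conditions: 19, 2,4,6-trichlorobenzoyl chloride, Et3N, toluene, rt; then 18, 80 °C
Reagents that add atoms: none
Why: Yamaguchi-type mixed-anhydride acylation run without DMAP, a protocol known to transfer the angeloyl group with its Z geometry intact, esterifies the C8 hydroxyl with retention at C8.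

Step 13
Reactants: 20 (3aR,4R,6S,7S,7aR)-6-ethenyl-6-methyl-3-methylidene-2-oxo-7-(prop-1-en-2-yl)octahydro-1-benzofuran-4-yl (2Z)-2-methylbut-2-enoate
Product: 22 (3aR,4R,6S,7R,7aR)-6-ethenyl-6-methyl-3-methylidene-2-oxo-7-(3-oxoprop-1-en-2-yl)octahydro-1-benzofuran-4-yl (2Z)-2-methylbut-2-enoate, via allylic alcohol 21 (not isolated)
Conditions: SeO2 (0.5 equiv), t-BuOOH, CH2Cl2, rt; filtration; then Dess–Martin periodinane, CH2Cl2, 0 °C
Reagents that add atoms: tert-butyl hydroperoxide, CC(C)(C)OO
Why: Riley allylic oxidation (ene reaction then [2,3]-shift) should pick the methyl of the only electron-rich alkene with accessible allylic hydrogens (the vinyl group has none, the two enoate alkenes are electron-poor and C5–H is tertiary and hindered), and Dess–Martin oxidation of the crude converges alcohol 21 and any enal to 22.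

Step 14
Reactants: 22 (3aR,4R,6S,7R,7aR)-6-ethenyl-6-methyl-3-methylidene-2-oxo-7-(3-oxoprop-1-en-2-yl)octahydro-1-benzofuran-4-yl (2Z)-2-methylbut-2-enoate
Product: 23 2-[(3aR,4R,6S,7R,7aR)-6-ethenyl-6-methyl-4-{[(2Z)-2-methylbut-2-enoyl]oxy}-3-methylidene-2-oxooctahydro-1-benzofuran-7-yl]prop-2-enoic acid (target, CNP0256928.2)
Conditions: NaClO2, NaH2PO4, 2-methyl-2-butene, t-BuOH/H2O, 0 °C to rt
Reagents that add atoms: sodium chlorite, [Na+].[O-]Cl=O
Why: Pinnick oxidation converts the enal into the acrylic acid under buffered conditions with 2-methyl-2-butene as hypochlorite scavenger, which should leave the angelate, the methylene lactone and all stereocentres untouched.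

**Compound list**

1 | tert-butyl(but-3-yn-1-yloxy)dimethylsilane | C#CCCO[Si](C)(C)C(C)(C)C | starting material
2 | [(1E)-4-{[tert-butyl(dimethyl)silyl]oxy}-2-methylbut-1-en-1-yl](dimethyl)alumane (alkenylalane, not isolated) | C/C(CCO[Si](C)(C)C(C)(C)C)=C\[Al](C)C | intermediate
3 | (2E)-5-{[tert-butyl(dimethyl)silyl]oxy}-3-methylpent-2-en-1-ol | C/C(CCO[Si](C)(C)C(C)(C)C)=C\CO | intermediate
4 | 3-methylbut-3-enoic acid | C=C(C)CC(=O)O | starting material
5 | (2E)-5-{[tert-butyl(dimethyl)silyl]oxy}-3-methylpent-2-en-1-yl 3-methylbut-3-enoate | C=C(C)CC(=O)OC/C=C(\C)CCO[Si](C)(C)C(C)(C)C | intermediate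
6 | boron enolate of 5 (O-boryl ketene acetal, isopropenyl cis to the allyloxy group, (4R,5R)-diazaborolidine on oxygen; not isolated) | C=C(C)/C=C(\OC/C=C(\C)CCO[Si](C)(C)C(C)(C)C)OB1N(S(=O)(=O)c2cc(cc(c2)C(F)(F)F)C(F)(F)F)[C@H](c2ccccc2)[C@@H](c2ccccc2)N1S(=O)(=O)c1cc(cc(c1)C(F)(F)F)C(F)(F)F | intermediate
7 | (2S,3S)-5-{[tert-butyl(dimethyl)silyl]oxy}-3-ethenyl-3-methyl-2-(prop-1-en-2-yl)pentanoic acid | C=C[C@](C)(CCO[Si](C)(C)C(C)(C)C)[C@@H](C(=O)O)C(C)=C | intermediate
8 | (2S,3S)-5-{[tert-butyl(dimethyl)silyl]oxy}-3-ethenyl-N-methoxy-N,3-dimethyl-2-(prop-1-en-2-yl)pentanamide | C=C[C@](C)(CCO[Si](C)(C)C(C)(C)C)[C@@H](C(=O)N(C)OC)C(C)=C | intermediate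
9 | (2S,3S)-3-ethenyl-5-hydroxy-N-methoxy-N,3-dimethyl-2-(prop-1-en-2-yl)pentanamide | C=C[C@](C)(CCO)[C@@H](C(=O)N(C)OC)C(C)=C | intermediate
10 | (2S,3S)-3-ethenyl-N-methoxy-N,3-dimethyl-5-oxo-2-(prop-1-en-2-yl)pentanamide | C=C[C@](C)(CC=O)[C@@H](C(=O)N(C)OC)C(C)=C | intermediate
11 | tributyl(propa-1,2-dien-1-yl)stannane | C=C=C[Sn](CCCC)(CCCC)CCCC | starting material
12 | (2S,3S,5R)-3-ethenyl-5-hydroxy-N-methoxy-N,3-dimethyl-2-(prop-1-en-2-yl)octa-6,7-dienamide | C=C[C@](C)(C[C@@H](O)C=C=C)[C@@H](C(=O)N(C)OC)C(C)=C | intermediate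
13 | (2S,3S,5R)-5-{[tert-butyl(dimethyl)silyl]oxy}-3-ethenyl-N-methoxy-N,3-dimethyl-2-(prop-1-en-2-yl)octa-6,7-dienamide | C=C[C@](C)(C[C@@H](O[Si](C)(C)C(C)(C)C)C=C=C)[C@@H](C(=O)N(C)OC)C(C)=C | intermediate
14 | (2S,3S,5R)-5-{[tert-butyl(dimethyl)silyl]oxy}-3-ethenyl-3-methyl-2-(prop-1-en-2-yl)octa-6,7-dienal | C=C[C@](C)(C[C@@H](O[Si](C)(C)C(C)(C)C)C=C=C)[C@@H](C=O)C(C)=C | intermediate
15 | nickelalactone (allylnickel carboxylate from 14 and CO2; syn/anti-equilibrating, DBU ligands omitted; not isolated) | C=C[C@](C)(C[C@@H](O[Si](C)(C)C(C)(C)C)C=C1C[Ni]OC1=O)[C@@H](C=O)C(C)=C | intermediate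
16 | hydroxy acid (seco acid of 17 with free C6 hydroxyl and C12 acid, configuration as in 17; not isolated) | C=C[C@]1(C)C[C@@H](O[Si](C)(C)C(C)(C)C)[C@@H](C(=C)C(=O)O)[C@H](O)[C@H]1C(C)=C | intermediate
17 | (3aS,4R,6S,7S,7aR)-4-{[tert-butyl(dimethyl)silyl]oxy}-6-ethenyl-6-methyl-3-methylidene-7-(prop-1-en-2-yl)hexahydro-1-benzofuran-2(3H)-one | C=C[C@]1(C)C[C@@H](O[Si](C)(C)C(C)(C)C)[C@H]2C(=C)C(=O)O[C@@H]2[C@H]1C(C)=C | intermediate
18 | (3aR,4R,6S,7S,7aR)-6-ethenyl-4-hydroxy-6-methyl-3-methylidene-7-(prop-1-en-2-yl)hexahydro-1-benzofuran-2(3H)-one | C=C[C@]1(C)C[C@@H](O)[C@H]2C(=C)C(=O)O[C@@H]2[C@H]1C(C)=C | intermediate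
19 | angelic acid, (2Z)-2-methylbut-2-enoic acid | C/C=C(/C)C(=O)O | starting material
20 | (3aR,4R,6S,7S,7aR)-6-ethenyl-6-methyl-3-methylidene-2-oxo-7-(prop-1-en-2-yl)octahydro-1-benzofuran-4-yl (2Z)-2-methylbut-2-enoate | C=C[C@]1(C)C[C@@H](OC(=O)/C(C)=C\C)[C@H]2C(=C)C(=O)O[C@@H]2[C@H]1C(C)=C | intermediate
21 | (3aR,4R,6S,7R,7aR)-6-ethenyl-7-(3-hydroxyprop-1-en-2-yl)-6-methyl-3-methylidene-2-oxooctahydro-1-benzofuran-4-yl (2Z)-2-methylbut-2-enoate (not isolated) | C=C[C@]1(C)C[C@@H](OC(=O)/C(C)=C\C)[C@H]2C(=C)C(=O)O[C@@H]2[C@H]1C(=C)CO | intermediate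
22 | (3aR,4R,6S,7R,7aR)-6-ethenyl-6-methyl-3-methylidene-2-oxo-7-(3-oxoprop-1-en-2-yl)octahydro-1-benzofuran-4-yl (2Z)-2-methylbut-2-enoate | C=C[C@]1(C)C[C@@H](OC(=O)/C(C)=C\C)[C@H]2C(=C)C(=O)O[C@@H]2[C@H]1C(=C)C=O | intermediate
23 | 2-[(3aR,4R,6S,7R,7aR)-6-ethenyl-6-methyl-4-{[(2Z)-2-methylbut-2-enoyl]oxy}-3-methylidene-2-oxooctahydro-1-benzofuran-7-yl]prop-2-enoic acid | C=C[C@]1(C)C[C@@H](OC(=O)/C(C)=C\C)[C@H]2C(=C)C(=O)O[C@@H]2[C@H]1C(=C)C(=O)O | target

Total step count: 14
Longest linear sequence: 14 steps (from 1 to 23)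

**Steps most likely to fail**

1. Step 10 (Proposed new method). What may go wrong:
   - ring closure through the kinetically formed allylnickel geometry, or through direct nickel-mediated aldehyde–allene coupling, either of which leads to cis ring fusion;
   - closure through the alternative chair, because of the 1,3-diaxial C10 methyl/C8 silyloxy contact, which inverts the facial sense at C6 and C7;
   - base-induced epimerization or alkene migration at C5 before cyclization.

   Fallback (known reaction types; sets out from 13, comes back at 17): copper-catalysed silacarboxylation of the allene in 13 (PhMe2Si–Bpin, CO2, Cu(OAc)2, PCy3) should give the 2-carboxy allylsilane F1. Reduction with i-Bu2AlH at −78 °C, where the aluminium carboxylate is inert, unmasks the aldehyde F2. BF3·OEt2 then triggers an intramolecular Hosomi–Sakurai cyclization through an open transition state, the mode known to favour trans-fused α-methylene lactones, and the hydroxy acid 16 so formed lactonizes to 17.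

2. Step 13. What may go wrong: poor chemoselectivity of the allylic oxidation (attack at the tertiary C5–H or at the angelate methyls, over-oxidation) or low conversion of the hindered 1,1-disubstituted alkene.

   Fallback (sets out from 20, comes back at 22): ene-type chlorination of the isopropenyl group with hypochlorous acid (Ca(OCl)2, CO2, CH2Cl2/H2O) should give the allylic chloride F3, and Kornblum-type oxidation with trimethylamine N-oxide in DMSO converts it to 22.

3. Step 12. What may go wrong: slow acylation of the axial C8 hydroxyl next to the syn-axial C10 methyl, so that Z to E isomerization of the angeloyl group or translactonization to O8 becomes competitive.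

   Fallback (sets out from 18, comes back at 20): esterification with the small acid 2-[bis(2,2,2-trifluoroethoxy)phosphoryl]propanoic acid (DCC, DMAP cat.) should give the phosphonate ester F4. Still–Gennari olefination with acetaldehyde (KN(SiMe3)2, 18-crown-6, THF, −78 °C) then builds the Z-configured 2-methylbut-2-enoate on the ring oxygen and gives 20.

**Further compounds**

F1 | step 10 | (2Z)-2-{[dimethyl(phenyl)silyl]methyl}alk-2-enoic acid from 13 (C8 cis to the silylmethyl group; Weinreb amide and C8 silyl ether retained) | C=C[C@](C)(C[C@@H](O[Si](C)(C)C(C)(C)C)/C=C(\C[Si](C)(C)c1ccccc1)C(=O)O)[C@@H](C(=O)N(C)OC)C(C)=C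
F2 | step 10 | C6 aldehyde corresponding to F1 | C=C[C@](C)(C[C@@H](O[Si](C)(C)C(C)(C)C)/C=C(\C[Si](C)(C)c1ccccc1)C(=O)O)[C@@H](C=O)C(C)=C
F3 | step 13 | (3aR,4R,6S,7R,7aR)-7-(3-chloroprop-1-en-2-yl)-6-ethenyl-6-methyl-3-methylidene-2-oxooctahydro-1-benzofuran-4-yl (2Z)-2-methylbut-2-enoate | C=C[C@]1(C)C[C@@H](OC(=O)/C(C)=C\C)[C@H]2C(=C)C(=O)O[C@@H]2[C@H]1C(=C)CCl
F4 | step 12 | 2-[bis(2,2,2-trifluoroethoxy)phosphoryl]propanoate ester of 18 at O8 (mixture at the phosphonate α-carbon) | C=C[C@]1(C)C[C@@H](OC(=O)C(C)P(=O)(OCC(F)(F)F)OCC(F)(F)F)[C@H]2C(=C)C(=O)O[C@@H]2[C@H]1C(C)=C
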